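Late in this flask the question is how much of the first rate is left, so you follow that rate alone, as fractions of the charge, and leave the concentrations aside.

Ry 1.0 M; Kj 1.20 M; Dw 0.500 M; time 20 min

    Ji + Ry → Ji.Ry (k1 = 0.10 M⁻¹ min⁻¹)
    Ry + Kj ⇌ Ji + Ul (K2 = 0.30, k2 = 0.096 M⁻¹ min⁻¹)
    Ji + Kj ⇌ Ji.Kj, settled at all times (K3 = 1.9 M⁻¹)
    Dw + Ji → Dw.Ji (k4 = 0.80 M⁻¹ min⁻¹)
    Ul + Kj ⇌ Ji + Dz (K5 = 1.3, k5 = 0.22 M⁻¹ min⁻¹)

- part of the Ry that has reacted at 20 min
- share of the unused Kj that is free and not bound as Ji.Kj, at 20 min

- for Ji the Ji.Kj is counted in
- run time (flask): 20 min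

You start with Ry leaving by the first exchange at 0.115 min⁻¹ of its charge. Two factors slow this: the fraction of Ry not yet exchanged and the fraction of Kj left. As a simplification of mine I charge two Kj per exchanged Ry, as if each Ul went on to Dz at once, which overcounts the Kj spent wherever Ul still stands in the flask. On that count Kj is the limiting reagent, with enough for 60.0 % of the Ry to pass through both exchanges. Leaving the way back out, the rate integrates on one number, the exchange clock, the rate constant of the first exchange times the Ry charge times the time, 1.92, together with the Kj-per-Ry ratio: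

ratio = 1.20

W = exp[clock × (2 − ratio)] = 4.65

exchanged fraction x = ratio × (W − 1) / (2W − ratio) = 54.1 %

Ry factor 45.9 % × Kj factor 9.83 % = 4.51 % of the first rate

Unslowed, the same clock would have taken 90.0 % of the Ry, so the accumulated slowing is what brings it down to x. Ry also has a second exit: freed Ji goes to Ry or to Dw, and Dw takes it faster (1.7 min against 6.9 min). If Ry and Dw fall alike, Ji.Ry reaches 12.5 % of the Ry as Dw is used. So I commit to 66.6 %, and my reckoning stops there, without fr.

The forecast gives 61 % (57 % to 65 %), lower than mine, and 80 % (76 % to 84 %), noting: “The reverse reactions become important late, so net exchange slows.”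

The flask gives 61.8 % and 79.0 %, both inside the forecast's ranges, while my figure stands 4.8 percentage points above the first; of the Kj charge, 27 % is left unbound at 20.0 min. On the neighbour flask, charged with 0.72 M of Kj, the same clock gives W = 11.7, an exchanged fraction of 34.0 %, and with the Ji.Ry term 46.5 %. That neighbour flask stands at 46.5 %, with 10.0 % of its Ry as Ji.Ry.

The constants used here were set for the occasion, and the outcome is calculated.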